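**Plan**
- Retrosynthesis: remove the silyl group; cut the oxirane bond C4–C5 (and with it C4–O) of the 4,5-epoxycyclodec-1(10)-ene to give an acyclic C5 aldehyde carrying a C4 diphenylsulfonium group; then cut C9–C10 (Nozaki–Hiyama–Kishi), the three ester C–O bonds, C5–C6 (Weinreb ketone) and C7–C8 (Evans aldol).
- Forward: the C5–C9 chain is built first, the C10–C4 arm is added at C9, all three esters are installed, and a single ring-forming event then makes the ten-membered carbocycle and the oxirane together; no other ring is formed.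
- Enabling feature: the oxirane O–C4–C5 lies inside the C1–C10 ring. C5 is an oxirane CH next to the C6 acyloxy stereocentre (an α-acyloxy aldehyde in retrosynthesis), and C4 is a methyl-bearing quaternary oxirane carbon (the ylide carbon of a sec-alkyl diphenylsulfonium), so an intramolecular sulfur-ylide epoxidation closes both rings.
- Stereochemistry: C7/C8 from the (S)-benzyloxazolidinone (Evans syn aldol); C6 from C8 (1,3-anti Evans–Tishchenko, which also installs the tiglate); C9 from C8 (Felkin NHK addition); C4/C5 from C6 and the E-alkene tether in the ring closure; side-chain C2′/C3′ from a second Evans aldol ((R)-auxiliary).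

Key step: step 21

Remark: locants C1–C15 are the germacrane locants of the target (oxirane C4–C5, esters on O6/O8/O9, isopropyl on C7, alkene C1=C10).
Remark: the sulfur-bearing carbon (future C4) is carried as both epimers because it becomes the ylide carbon in step 21; it is drawn without a descriptor in 5–8 and 31–36.

**Route**

Step 1
Reactants: 1 pentane-2,4-dione; 2 1-bromobut-2-yne
Product: 4 hept-5-yn-2-one, via 3-(but-2-yn-1-yl)pentane-2,4-dione 3 (not isolated)
Conditions: K2CO3, EtOH, reflux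
Reagents that add atoms: none
Why: C-alkylation of the diketone anion followed by in situ retro-Claisen deacetylation by ethanol (alkylation–cleavage route to methyl ketones) should give the alkynyl methyl ketone directly.

Step 2
Reactants: 4 hept-5-yn-2-one
Product: 5 hept-5-yn-2-ol (racemic)
Conditions: NaBH4, MeOH, 0 °C
Reagents that add atoms: none
Why: Borohydride reduction of the ketone; the carbinol carbon is deliberately left racemic because it ends as the ylide carbon.

Step 3
Reactants: 5 hept-5-yn-2-ol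
Product: 7 (5E)-6-iodohept-5-en-2-ol, via alkenylzirconocene chloride 6 (not isolated)
Conditions: Cp2Zr(H)Cl (3 equiv), THF, rt to 45 °C; then I2, 0 °C
Reagents that add atoms: iodine, II
Why: Syn hydrozirconation of the 2-alkyne with excess Schwartz reagent should equilibrate zirconium to the methyl-bearing carbon, and iodinolysis with retention should give the (E)-2-iodo-2-alkene (hydrozirconation–iodination).

Step 4
Reactants: 7 (5E)-6-iodohept-5-en-2-ol
Product: 8 [(5E)-6-iodohept-5-en-2-yl](phenyl)sulfane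
Conditions: PhSSPh, PBu3, pyridine, rt
Reagents that add atoms: diphenyl disulfide, c1ccc(SSc2ccccc2)cc1
Why: Hata thioetherification (alkoxyphosphonium displaced by thiolate in an SN2 step) should convert the secondary alcohol into the phenyl sulfide without touching the vinyl iodide.

Step 5
Reactants: 9 (4R)-4-benzyl-3-propanoyl-1,3-oxazolidin-2-one; 10 acetaldehyde
Product: 12 (4R)-4-benzyl-3-[(2R,3S)-3-hydroxy-2-methylbutanoyl]-1,3-oxazolidin-2-one, via dibutylboron Z-enolate 11 (not isolated)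
Conditions: Bu2BOTf, iPr2NEt, CH2Cl2, −78 to 0 °C; then pH 7 buffer, MeOH, H2O2
Reagents that add atoms: none
Why: Evans syn aldol through the Z-boron enolate and a Zimmerman–Traxler transition state; the (R)-benzyl auxiliary should set 2′R,3′S.

Step 6
Reactants: 12 aldol adduct
Product: 13 (4R)-4-benzyl-3-[(2R,3S)-3-{[tert-butyl(dimethyl)silyl]oxy}-2-methylbutanoyl]-1,3-oxazolidin-2-one
Conditions: TBSOTf, 2,6-lutidine, CH2Cl2, −78 to 0 °C
Reagents that add atoms: tert-butyldimethylsilyl triflate, CC(C)(C)[Si](C)(C)OS(=O)(=O)C(F)(F)F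
Why: Silylation of the secondary alcohol with a silyl triflate blocks the side-chain hydroxyl through all later acylations.

Step 7
Reactants: 13 silylated imide
Product: 15 (2R,3S)-3-{[tert-butyl(dimethyl)silyl]oxy}-2-methylbutanoic acid, via peroxy acid 14 (not isolated)
Conditions: LiOH, H2O2, THF/H2O, 0 °C; then Na2SO3; then 1 M HCl
Reagents that add atoms: hydrogen peroxide, OO
Why: Lithium hydroperoxide attacks the exocyclic imide carbonyl selectively (Evans auxiliary cleavage) without epimerising C2′, and sulfite reduces the peracid to the acid.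

Step 8
Reactants: 16 tributyl(iodomethyl)stannane; 17 (4-methoxyphenyl)methanol
Product: 18 tributyl{[(4-methoxyphenyl)methoxy]methyl}stannane
Conditions: NaH, THF/DMF, 0 °C to rt
Reagents that add atoms: none
Why: Williamson etherification at the primary iodomethylstannane should give the Still-type α-alkoxymethylstannane.

Step 9
Reactants: 19 (4S)-4-benzyl-3-(3-methylbutanoyl)-1,3-oxazolidin-2-one; 20 {[tert-butyl(dimethyl)silyl]oxy}acetaldehyde
Product: 22 (4S)-4-benzyl-3-[(2S,3S)-4-{[tert-butyl(dimethyl)silyl]oxy}-3-hydroxy-2-(propan-2-yl)butanoyl]-1,3-oxazolidin-2-one, via dibutylboron Z-enolate 21 (not isolated)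
Conditions: Bu2BOTf, iPr2NEt, CH2Cl2, −78 to 0 °C; then pH 7 buffer, MeOH, H2O2
Reagents that add atoms: none
Why: Evans syn aldol; the (S)-benzyl auxiliary directs the aldehyde to the enolate face that sets C7 and C8 in the 7,8-syn relationship of the target.

Step 10
Reactants: 22 aldol adduct
Product: 23 (2S,3S)-4-{[tert-butyl(dimethyl)silyl]oxy}-3-hydroxy-N-methoxy-N-methyl-2-(propan-2-yl)butanamide
Conditions: MeNH(OMe)·HCl, AlMe3, CH2Cl2/THF, −20 to 0 °C
Reagents that add atoms: N,O-dimethylhydroxylamine hydrochloride, CNOC.Cl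
Why: Weinreb transamidation with the aluminium amide, assisted by the free β-hydroxyl, should remove the auxiliary without epimerising C7.

Step 11
Reactants: 23 Weinreb amide; 18 tributyl{[(4-methoxyphenyl)methoxy]methyl}stannane
Product: 25 (3S,4S)-5-{[tert-butyl(dimethyl)silyl]oxy}-4-hydroxy-1-[(4-methoxyphenyl)methoxy]-3-(propan-2-yl)pentan-2-one, via [(4-methoxyphenyl)methoxy]methyllithium 24 (not isolated)
Conditions: 18 (3 equiv), n-BuLi, THF, −78 °C; then 23, −78 °C; aq. NH4Cl
Reagents that add atoms: none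
Why: Tin–lithium exchange gives the α-alkoxymethyllithium, which adds once to the Weinreb amide (chelated tetrahedral intermediate) and brings in C5 as a protected carbinol.

Step 12
Reactants: 25 β-hydroxy ketone; 26 (2E)-2-methylbut-2-enal
Product: 27 (2S,3R,4S)-1-{[tert-butyl(dimethyl)silyl]oxy}-4-hydroxy-5-[(4-methoxyphenyl)methoxy]-3-(propan-2-yl)pentan-2-yl (2E)-2-methylbut-2-enoate (O8 tiglate, free C6–OH)
Conditions: SmI2 (0.3 equiv), 26 (6 equiv), THF, −10 °C
Reagents that add atoms: none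
Why: Evans–Tishchenko reduction, in which samarium-templated intramolecular hydride transfer from the hemiacetal of the C8 alkoxide and tiglaldehyde to the C6 ketone should give the 6,8-anti diol with the tiglate left on O8.

Step 13
Reactants: 27 C6 alcohol; 15 (2R,3S)-3-{[tert-butyl(dimethyl)silyl]oxy}-2-methylbutanoic acid
Product: 28 diester (O6 silyloxybutanoate, O8 tiglate, C5–OPMB, C9–OTBS)
Conditions: 2-methyl-6-nitrobenzoic anhydride, DMAP, Et3N, CH2Cl2, rt
Reagents that add atoms: none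
Why: Shiina esterification through a mixed anhydride acylates the hindered secondary alcohol under mild basic conditions that should not epimerise the α-methyl acid.

Step 14
Reactants: 28 diester
Product: 29 primary alcohol (C9–OH)
Conditions: HF·pyridine, pyridine, THF, 0 °C
Reagents that add atoms: none
Why: Buffered HF·pyridine cleaves a primary TBS ether much faster than the secondary one on the side chain, and the acidic medium disfavours acyl migration.

Step 15
Reactants: 29 primary alcohol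
Product: 30 α-tigloyloxy aldehyde (C9 aldehyde)
Conditions: Dess–Martin periodinane, NaHCO3, CH2Cl2, 0 °C to rt
Reagents that add atoms: none
Why: Dess–Martin oxidation under buffered, non-basic conditions should give the epimerisable α-acyloxy aldehyde, which is used crude.

Step 16
Reactants: 30 C9 aldehyde; 8 [(5E)-6-iodohept-5-en-2-yl](phenyl)sulfane
Product: 31 allylic alcohol (9R)
Conditions: CrCl2 (6 equiv), NiCl2 (2 mol %), DMSO/THF, rt
Reagents that add atoms: none
Why: Nozaki–Hiyama–Kishi coupling forms C9–C10 with retention of the E-alkene and tolerates the esters and the sulfide; polar Felkin–Anh control by the C8 acyloxy group should set C9 in the 8,9-anti sense.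

Step 17
Reactants: 31 allylic alcohol
Product: 32 allylic acetate (O9 acetate)
Conditions: Ac2O, DMAP, pyridine, CH2Cl2, rt
Reagents that add atoms: acetic anhydride, CC(=O)OC(C)=O
Why: DMAP-catalysed acetylation of the only free hydroxyl completes the three-ester pattern of the target.

Step 18
Reactants: 32 sulfide
Product: 33 diphenyl(sec-alkyl)sulfonium triflate
Conditions: Ph2I+ TfO− (1.5 equiv), Cu(OAc)2 (5 mol %), 1,2-dichloroethane, 90 °C
Reagents that add atoms: diphenyliodonium triflate, c1ccc([I+]c2ccccc2)cc1.[O-]S(=O)(=O)C(F)(F)F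
Why: Copper-catalysed S-arylation of an alkyl aryl sulfide with a diaryliodonium salt (Crivello-type sulfonium synthesis) should give a sulfonium whose only α-hydrogen is at C4.

Step 19
Reactants: 33 sulfonium triflate
Product: 34 primary alcohol (C5–OH) sulfonium triflate
Conditions: DDQ, CH2Cl2/pH 7 buffer, 0 °C to rt
Reagents that add atoms: none
Why: Oxidative cleavage of the 4-methoxybenzyl ether by DDQ is neutral and leaves the esters, the silyl ether, the alkenes and the electron-poor sulfonium untouched.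

Step 20
Reactants: 34 primary alcohol
Product: 35 seco aldehyde (C5 aldehyde, C4 diphenylsulfonium triflate)
Conditions: Dess–Martin periodinane, NaHCO3, CH2Cl2, 0 °C
Reagents that add atoms: none
Why: Dess–Martin oxidation of the freshly released alcohol, done at once to forestall 1,2-acyl migration, should give the α-acyloxy aldehyde for ring closure.

Step 21
Reactants: 35 seco aldehyde
Product: 38 O-TBS-protected target, via sulfonium ylide 36 (not isolated), via betaine 37 (not isolated)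
Conditions: LiHMDS (1.1 equiv, added over 6 h), THF, 1 mM, −78 to −30 °C
Reagents that add atoms: none
Why: Proposed new method: LiHMDS removes the only α-hydrogen of the diphenylsulfonium group (C4–H, about ten pK units more acidic than the ester α-hydrogens), the ylide carbon C4 adds to the C5 aldehyde and the betaine alkoxide displaces diphenyl sulfide at C4 with inversion, as in Corey–Chaykovsky epoxidation with diphenylsulfonium isopropylide and in the intramolecular sulfonium-ylide epoxidations that form five- to seven-membered rings, which are the closest precedents; a ten-membered carbocycle closed this way is not known. The ten-membered ring closes by 10-exo-trig addition of C4 to C5=O and the oxirane by 3-exo-tet displacement. C5 is controlled by the C6 stereocentre: the carbonyl oxygen must point away from the forming ring (anti to C6–C7) and the C6–O bond lies anti to the incoming ylide carbon (polar Felkin–Anh), which should place O5 syn to O6 (5R). C4 follows from the transoid approach (C3 anti to C6) favoured by the rigid E-C1=C10 tether and the anti-betaine closure, which should give the trans-oxirane (4R). The step needs intramolecular over intermolecular addition and ylide formation over aldehyde enolisation or E2 loss of diphenyl sulfide; the 1 mM concentration, slow base addition at −78 °C and the hindered tertiary C6–H are meant to secure this.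

Step 22
Reactants: 38 O-TBS-protected target
Product: 39 CNP0218463.1
Conditions: TBAF/AcOH (1:1), THF, 0 °C to rt
Reagents that add atoms: none
Why: Acetic acid-buffered fluoride desilylation frees the side-chain hydroxyl without acid that would trigger transannular opening of the oxirane or base that would move the esters.

**Compound list**

1 | pentane-2,4-dione | CC(=O)CC(C)=O | starting material
2 | 1-bromobut-2-yne | CC#CCBr | starting material
3 | 3-(but-2-yn-1-yl)pentane-2,4-dione | CC#CCC(C(C)=O)C(C)=O | intermediate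
4 | hept-5-yn-2-one | CC#CCCC(C)=O | intermediate
5 | hept-5-yn-2-ol (racemic) | CC#CCCC(C)O | intermediate
6 | (E)-6-zirconated hept-5-en-2-ol as its O-zirconocene alkoxide (alkenylzirconocene chloride) | C/C(=C\CCC(C)O[Zr](Cl)(C1C=CC=C1)C1C=CC=C1)[Zr](Cl)(C1C=CC=C1)C1C=CC=C1 | intermediate
7 | (5E)-6-iodohept-5-en-2-ol (racemic) | C/C(I)=C\CCC(C)O | intermediate
8 | [(5E)-6-iodohept-5-en-2-yl](phenyl)sulfane (racemic) | C/C(I)=C\CCC(C)Sc1ccccc1 | intermediate
9 | (4R)-4-benzyl-3-propanoyl-1,3-oxazolidin-2-one | CCC(=O)N1C(=O)OC[C@H]1Cc1ccccc1 | starting material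
10 | acetaldehyde | CC=O | starting material
11 | dibutylboron Z-enolate of 9 | C/C=C(\OB(CCCC)CCCC)N1C(=O)OC[C@H]1Cc1ccccc1 | intermediate
12 | (4R)-4-benzyl-3-[(2R,3S)-3-hydroxy-2-methylbutanoyl]-1,3-oxazolidin-2-one | O=C([C@H](C)[C@H](C)O)N1C(=O)OC[C@H]1Cc1ccccc1 | intermediate
13 | (4R)-4-benzyl-3-[(2R,3S)-3-{[tert-butyl(dimethyl)silyl]oxy}-2-methylbutanoyl]-1,3-oxazolidin-2-one | O=C([C@H](C)[C@H](C)O[Si](C)(C)C(C)(C)C)N1C(=O)OC[C@H]1Cc1ccccc1 | intermediate
14 | (2R,3S)-3-{[tert-butyl(dimethyl)silyl]oxy}-2-methylbutaneperoxoic acid | OOC(=O)[C@H](C)[C@H](C)O[Si](C)(C)C(C)(C)C | intermediate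
15 | (2R,3S)-3-{[tert-butyl(dimethyl)silyl]oxy}-2-methylbutanoic acid | OC(=O)[C@H](C)[C@H](C)O[Si](C)(C)C(C)(C)C | intermediate
16 | tributyl(iodomethyl)stannane | CCCC[Sn](CI)(CCCC)CCCC | starting material
17 | (4-methoxyphenyl)methanol | COc1ccc(CO)cc1 | starting material
18 | tributyl{[(4-methoxyphenyl)methoxy]methyl}stannane | CCCC[Sn](CCCC)(CCCC)COCc1ccc(OC)cc1 | intermediate
19 | (4S)-4-benzyl-3-(3-methylbutanoyl)-1,3-oxazolidin-2-one | CC(C)CC(=O)N1C(=O)OC[C@@H]1Cc1ccccc1 | starting material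
20 | {[tert-butyl(dimethyl)silyl]oxy}acetaldehyde | O=CCO[Si](C)(C)C(C)(C)C | starting material
21 | dibutylboron Z-enolate of 19 | CC(C)/C=C(\OB(CCCC)CCCC)N1C(=O)OC[C@@H]1Cc1ccccc1 | intermediate
22 | (4S)-4-benzyl-3-[(2S,3S)-4-{[tert-butyl(dimethyl)silyl]oxy}-3-hydroxy-2-(propan-2-yl)butanoyl]-1,3-oxazolidin-2-one | O=C([C@@H](C(C)C)[C@H](O)CO[Si](C)(C)C(C)(C)C)N1C(=O)OC[C@@H]1Cc1ccccc1 | intermediate
23 | (2S,3S)-4-{[tert-butyl(dimethyl)silyl]oxy}-3-hydroxy-N-methoxy-N-methyl-2-(propan-2-yl)butanamide | CON(C)C(=O)[C@@H](C(C)C)[C@H](O)CO[Si](C)(C)C(C)(C)C | intermediate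
24 | [(4-methoxyphenyl)methoxy]methyllithium | [Li]COCc1ccc(OC)cc1 | intermediate
25 | (3S,4S)-5-{[tert-butyl(dimethyl)silyl]oxy}-4-hydroxy-1-[(4-methoxyphenyl)methoxy]-3-(propan-2-yl)pentan-2-one | COc1ccc(COCC(=O)[C@@H](C(C)C)[C@H](O)CO[Si](C)(C)C(C)(C)C)cc1 | intermediate
26 | (2E)-2-methylbut-2-enal | C/C=C(\C)C=O | starting material
27 | (2S,3R,4S)-1-{[tert-butyl(dimethyl)silyl]oxy}-4-hydroxy-5-[(4-methoxyphenyl)methoxy]-3-(propan-2-yl)pentan-2-yl (2E)-2-methylbut-2-enoate | COc1ccc(COC[C@@H](O)[C@@H](C(C)C)[C@H](OC(=O)/C(C)=C/C)CO[Si](C)(C)C(C)(C)C)cc1 | intermediate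
28 | C5–C9 chain: C5–OPMB, O6 (2R,3S)-3-(TBS-oxy)-2-methylbutanoate, C7 isopropyl, O8 tiglate, C9–OTBS; C6–C8 as in the target | COc1ccc(COC[C@@H](OC(=O)[C@H](C)[C@H](C)O[Si](C)(C)C(C)(C)C)[C@@H](C(C)C)[C@H](OC(=O)/C(C)=C/C)CO[Si](C)(C)C(C)(C)C)cc1 | intermediate
29 | as 28 with free primary C9–OH | COc1ccc(COC[C@@H](OC(=O)[C@H](C)[C@H](C)O[Si](C)(C)C(C)(C)C)[C@@H](C(C)C)[C@H](OC(=O)/C(C)=C/C)CO)cc1 | intermediate
30 | as 28 with C9 aldehyde | COc1ccc(COC[C@@H](OC(=O)[C@H](C)[C@H](C)O[Si](C)(C)C(C)(C)C)[C@@H](C(C)C)[C@H](OC(=O)/C(C)=C/C)C=O)cc1 | intermediate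
31 | C5–C4 seco chain with free C9–OH (9R), E-C1=C10, C4–SPh, C5–OPMB | COc1ccc(COC[C@@H](OC(=O)[C@H](C)[C@H](C)O[Si](C)(C)C(C)(C)C)[C@@H](C(C)C)[C@H](OC(=O)/C(C)=C/C)[C@H](O)/C(C)=C/CCC(C)Sc2ccccc2)cc1 | intermediate
32 | as 31 with O9 acetate | COc1ccc(COC[C@@H](OC(=O)[C@H](C)[C@H](C)O[Si](C)(C)C(C)(C)C)[C@@H](C(C)C)[C@H](OC(=O)/C(C)=C/C)[C@H](OC(C)=O)/C(C)=C/CCC(C)Sc2ccccc2)cc1 | intermediate
33 | as 32 with C4 diphenylsulfonium triflate | COc1ccc(COC[C@@H](OC(=O)[C@H](C)[C@H](C)O[Si](C)(C)C(C)(C)C)[C@@H](C(C)C)[C@H](OC(=O)/C(C)=C/C)[C@H](OC(C)=O)/C(C)=C/CCC(C)[S+](c2ccccc2)c2ccccc2)cc1.[O-]S(=O)(=O)C(F)(F)F | intermediate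
34 | as 33 with free primary C5–OH | OC[C@@H](OC(=O)[C@H](C)[C@H](C)O[Si](C)(C)C(C)(C)C)[C@@H](C(C)C)[C@H](OC(=O)/C(C)=C/C)[C@H](OC(C)=O)/C(C)=C/CCC(C)[S+](c1ccccc1)c1ccccc1.[O-]S(=O)(=O)C(F)(F)F | intermediate
35 | seco aldehyde: C5 aldehyde, C4 diphenylsulfonium triflate, all three esters in place | O=C[C@@H](OC(=O)[C@H](C)[C@H](C)O[Si](C)(C)C(C)(C)C)[C@@H](C(C)C)[C@H](OC(=O)/C(C)=C/C)[C@H](OC(C)=O)/C(C)=C/CCC(C)[S+](c1ccccc1)c1ccccc1.[O-]S(=O)(=O)C(F)(F)F | intermediate
36 | C4 diphenylsulfonium ylide of 35 | O=C[C@@H](OC(=O)[C@H](C)[C@H](C)O[Si](C)(C)C(C)(C)C)[C@@H](C(C)C)[C@H](OC(=O)/C(C)=C/C)[C@H](OC(C)=O)/C(C)=C/CC[C-](C)[S+](c1ccccc1)c1ccccc1 | intermediate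
37 | ten-membered betaine: C5 alkoxide, C4 diphenylsulfonium (drawn as zwitterion) | C/C=C(\C)C(=O)O[C@H]1[C@H](C(C)C)[C@H](OC(=O)[C@H](C)[C@H](C)O[Si](C)(C)C(C)(C)C)[C@@H]([O-])[C@@](C)([S+](c2ccccc2)c2ccccc2)CC/C=C(\C)[C@H]1OC(C)=O | intermediate
38 | O-TBS-protected target (side-chain 3′-O-TBS) | C/C=C(\C)C(=O)O[C@H]1[C@H](C(C)C)[C@H](OC(=O)[C@H](C)[C@H](C)O[Si](C)(C)C(C)(C)C)[C@H]2O[C@]2(C)CC/C=C(\C)[C@H]1OC(C)=O | intermediate
39 | CNP0218463.1: (1(10)E,4R,5R,6S,7S,8S,9R)-9-acetoxy-4,5-epoxy-6-[(2R,3S)-3-hydroxy-2-methylbutanoyloxy]-8-tigloyloxygermacr-1(10)-ene | C/C=C(\C)C(=O)O[C@H]1[C@H](C(C)C)[C@H](OC(=O)[C@H](C)[C@H](C)O)[C@H]2O[C@]2(C)CC/C=C(\C)[C@H]1OC(C)=O | target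

**Totals and risks**

Total step count: 22. Longest linear sequence: 14 steps (steps 9–22, from 19).

Most likely to fail:

1. Step 21 (Proposed new method). The ylide may add intermolecularly and oligomerise. It may be quenched by proton transfer from C6–H, which would epimerise C6, or lose diphenyl sulfide by E2. Attack on the other aldehyde face or a cisoid closure would give diastereomeric oxiranes. The fallback is reductive carbonyl coupling followed by invertive oxirane closure, all known chemistry. Because SmI2 would cleave an α-acyloxy aldehyde, O6 is carried as a silyl ether. It sets out from 27 and returns at 38. Alcohol 27 is silylated (TBSOTf, 2,6-lutidine) to the bis-silyl ether F1. HF·pyridine frees the primary C9 alcohol F2, and Dess–Martin oxidation gives the aldehyde F3. NHK coupling with (5E)-6-iodohept-5-en-2-one F4 (from 7 by Dess–Martin oxidation; the chromium reagent spares the ketone) gives the 9R alcohol F5, which is acetylated to F6. DDQ gives the primary alcohol F7, and Dess–Martin oxidation gives the keto aldehyde F8. SmI2 (THF, 1 mM) closes C4–C5 by pinacol coupling to the cis-diol F9, with C5–OH anti to O6 by Felkin control. MsCl/Et3N gives the C5 mesylate F10, and KHMDS closes the oxirane with inversion at C5 to give F11. Buffered TBAF frees the C6 alcohol F12, which is esterified with 15 (MNBA, DMAP) to give 38.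

2. Step 18. The sec-alkyl sulfonium may eliminate thermally, or the copper–aryl species may arylate the anisyl ring or the alkene. The fallback makes the C–S bond by S-alkylation of diphenyl sulfide. It sets out from 30 (with 7) and returns at 33. Alcohol 7 is silylated (TESCl, imidazole) to F13. NHK coupling of 30 with F13 gives the alcohol F14, which is acetylated to F15. PPTS in MeOH removes the triethylsilyl group to give the secondary alcohol F16. Tf2O with 2,6-di-tert-butylpyridine at −78 °C, then diphenyl sulfide, gives 33 by SN2 displacement of the triflate.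

3. Step 16. Facial selectivity at C9 may be poor, or the tiglate may shift from O8 to the new chromium alkoxide. The fallback sets C9 by reagent control. It sets out from 31 (as its C9 epimer mixture) and returns at 31. MnO2 oxidises the allylic alcohol to the enone F17. CBS reduction (Me-CBS with catecholborane, toluene, −78 °C) then gives the 9R alcohol 31; the (R)-catalyst is the choice if the alkenyl group acts as the large substituent.

**Further compounds**

F1 | step 21 | 27 with O6-TBS (bis-silyl ether) | COc1ccc(COC[C@@H](O[Si](C)(C)C(C)(C)C)[C@@H](C(C)C)[C@H](OC(=O)/C(C)=C/C)CO[Si](C)(C)C(C)(C)C)cc1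
F2 | step 21 | F1 with free primary C9–OH | COc1ccc(COC[C@@H](O[Si](C)(C)C(C)(C)C)[C@@H](C(C)C)[C@H](OC(=O)/C(C)=C/C)CO)cc1
F3 | step 21 | C9 aldehyde with O6-TBS | COc1ccc(COC[C@@H](O[Si](C)(C)C(C)(C)C)[C@@H](C(C)C)[C@H](OC(=O)/C(C)=C/C)C=O)cc1
F4 | step 21 | (5E)-6-iodohept-5-en-2-one | C/C(I)=C\CCC(C)=O
F5 | step 21 | NHK adduct: 9R alcohol, C4 ketone, O6-TBS | COc1ccc(COC[C@@H](O[Si](C)(C)C(C)(C)C)[C@@H](C(C)C)[C@H](OC(=O)/C(C)=C/C)[C@H](O)/C(C)=C/CCC(C)=O)cc1
F6 | step 21 | O9 acetate of F5 | COc1ccc(COC[C@@H](O[Si](C)(C)C(C)(C)C)[C@@H](C(C)C)[C@H](OC(=O)/C(C)=C/C)[C@H](OC(C)=O)/C(C)=C/CCC(C)=O)cc1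
F7 | step 21 | F6 with free primary C5–OH | OC[C@@H](O[Si](C)(C)C(C)(C)C)[C@@H](C(C)C)[C@H](OC(=O)/C(C)=C/C)[C@H](OC(C)=O)/C(C)=C/CCC(C)=O
F8 | step 21 | keto aldehyde (C5 aldehyde, C4 ketone, O6-TBS) | O=C[C@@H](O[Si](C)(C)C(C)(C)C)[C@@H](C(C)C)[C@H](OC(=O)/C(C)=C/C)[C@H](OC(C)=O)/C(C)=C/CCC(C)=O
F9 | step 21 | ten-membered C4,C5 cis-diol (O6-TBS) | C/C=C(\C)C(=O)O[C@H]1[C@H](C(C)C)[C@H](O[Si](C)(C)C(C)(C)C)[C@H](O)[C@](C)(O)CC/C=C(\C)[C@H]1OC(C)=O
F10 | step 21 | C5 mesylate of F9 | C/C=C(\C)C(=O)O[C@H]1[C@H](C(C)C)[C@H](O[Si](C)(C)C(C)(C)C)[C@H](OS(C)(=O)=O)[C@](C)(O)CC/C=C(\C)[C@H]1OC(C)=O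
F11 | step 21 | macrocyclic 4,5-epoxide with O6-TBS, O8 tiglate, O9 acetate | C/C=C(\C)C(=O)O[C@H]1[C@H](C(C)C)[C@H](O[Si](C)(C)C(C)(C)C)[C@H]2O[C@]2(C)CC/C=C(\C)[C@H]1OC(C)=O
F12 | step 21 | macrocyclic 4,5-epoxide with free C6–OH | C/C=C(\C)C(=O)O[C@H]1[C@H](C(C)C)[C@H](O)[C@H]2O[C@]2(C)CC/C=C(\C)[C@H]1OC(C)=O
F13 | step 18 | triethyl{[(5E)-6-iodohept-5-en-2-yl]oxy}silane | C/C(I)=C\CCC(C)O[Si](CC)(CC)CC
F14 | step 18 | NHK adduct: 9R alcohol with C4–OTES | COc1ccc(COC[C@@H](OC(=O)[C@H](C)[C@H](C)O[Si](C)(C)C(C)(C)C)[C@@H](C(C)C)[C@H](OC(=O)/C(C)=C/C)[C@H](O)/C(C)=C/CCC(C)O[Si](CC)(CC)CC)cc1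
F15 | step 18 | O9 acetate of F14 | COc1ccc(COC[C@@H](OC(=O)[C@H](C)[C@H](C)O[Si](C)(C)C(C)(C)C)[C@@H](C(C)C)[C@H](OC(=O)/C(C)=C/C)[C@H](OC(C)=O)/C(C)=C/CCC(C)O[Si](CC)(CC)CC)cc1
F16 | step 18 | F15 with free C4–OH | COc1ccc(COC[C@@H](OC(=O)[C@H](C)[C@H](C)O[Si](C)(C)C(C)(C)C)[C@@H](C(C)C)[C@H](OC(=O)/C(C)=C/C)[C@H](OC(C)=O)/C(C)=C/CCC(C)O)cc1
F17 | step 16 | C9 enone from 31 | COc1ccc(COC[C@@H](OC(=O)[C@H](C)[C@H](C)O[Si](C)(C)C(C)(C)C)[C@@H](C(C)C)[C@H](OC(=O)/C(C)=C/C)C(=O)/C(C)=C/CCC(C)Sc2ccccc2)cc1
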